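The runs were generated by integration with made-up constants; the scatter is artificial.

Put side by side, the red run loses left-handed substrate faster than the green run, and a logarithmic scale shows you by how much. Here the single-handed free catalyst and the partner turn left-handed substrate into left-handed product.

| flask | left-handed substrate | right-handed substrate | partner | free catalyst | remark | time |
|---|---|---|---|---|---|---|
| red | 0.30 M | 0.30 M | 1.5 equiv | 0.05 mol% | the very flask that is asked about, followed so far |  |
| green | 0.15 M | 0.15 M | 1.5 equiv | 0.05 mol% | run made earlier |  |
| flask | 0.30 M | 0.30 M | 1.50 equiv | 0.05 mol% |  | 40 h |

| run | time / h | left-handed product / % | left-handed substrate / % |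
|---|---|---|---|
| red | 1.00 | 0.7 | 49.2 |
| red | 3.00 | 1.9 | 47.6 |
| red | 5.00 | 3.8 | 46.4 |
| red | 8.00 | 5.8 | 44.5 |
| green | 1.33 | 0.9 | 49.2 |
| green | 3.00 | 1.3 | 49.0 |
| green | 6.00 | 2.2 | 48.0 |
| green | 15.0 | 4.8 | 45.7 |

(scatter of a reading: 0.3 percentage points)

- free catalyst is single-handed; left-handed substrate and right-handed substrate are mirror images of each other, charged as a racemate, each of them at the stated concentration
- the numbers in the tables scatter with a standard deviation of 0.3 percentage points

- concentration of left-handed product at 40 h, in M
- concentration of left-handed substrate at 40 h, in M
- concentration of right-handed substrate at 40 h, in M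
- concentration of partner at 40 h, in M

From the last red reading, where left-handed substrate has fallen from half of the charge to 44.5%, you get 158 h as the decade time, the hours in which left-handed substrate falls by one power of ten on a straight logarithmic line. The red reading at 5.00 h gives 154 h, so the red curve starts straight, at 0.00437 M h⁻¹, and shows neither knee nor level within the scatter of 0.3 points. The green run, with catalyst, partner and substrate all at half the concentration, gives 384 h, which is 2.43 times longer; these three changed together, so this comparison does not separate their effects.

Now draw the red line on. At 40 h it has travelled a quarter of a decade, so I expect left-handed substrate at 0.168 M. Left-handed substrate and product add up to 50.3% in the last red reading, so I count what is lost as product, 0.132 M. The two curves then cross at 47.6 h, later than the asked time. The partner, charged at 0.450 M, should fall by that product to 0.318 M, and I leave right-handed substrate, which has no readings, near its charge.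

The forecast, whose reckoning finds “Overall order is therefore about 2”, gives 0.14 M of left-handed product, 0.16 M of left-handed substrate, 0.29 M of right-handed substrate and 0.75 M of partner, differing from my reckoning mainly in the partner. The flask gives 0.140 M, 0.166 M, 0.282 M and 0.298 M in that order.

    free catalyst + right-handed substrate ⇌ catalyst intermediate B (K = 5.10 M⁻¹, k = 47.4 M⁻¹ min⁻¹)
    partner + catalyst intermediate B → free catalyst + right-handed product (k = 0.565 M⁻¹ min⁻¹)
    partner + catalyst intermediate A → free catalyst + left-handed product (k = 1.44 M⁻¹ min⁻¹)
    free catalyst + left-handed substrate ⇌ catalyst intermediate A (K = 31.0 M⁻¹, k = 470 M⁻¹ min⁻¹)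
    left-handed substrate ⇌ right-handed substrate (k = 3.54 × 10⁻⁵ min⁻¹)

Now carry the decade time to a neighbouring flask, the same recipe with 0.02 mol% of free catalyst, read at 40 h. Assume, as neither run can test, that the decade time is inverse in the loading: it then stretches to 395 h, so this flask travels 0.101 of a decade and its left-handed substrate should stand at 0.238 M. In that flask catalyst intermediate A, the resting state, holds 74.3% of the catalyst, and left-handed substrate stands at 0.237 M.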